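**Plan**

Numbering: C1 ring-fusion CH, C2 lactone OCH, C3=C4 and C7=C8 the E-alkenes, C11–C12 the epoxide (C20 methyl on C12), C13 the CHOAc carbon, C14 the CH2, C15(=C17)–C16(=O) the lactone carbons.
Enabling feature: in the 14-membered carbocycle the trisubstituted C11–C12 oxirane lies next to oxygen-bearing C13. This triad is a masked (E)-2-methyl allylic alcohol and, one level further back, a C11≡C12 alkyne flanked by a C13 carbinol.
Cuts, in order: the acetyl C–O, the epoxide oxygen, C12–C20, then C11≡C12 (opens the 14-ring to a diyne with two methyl caps), then C1–C2 together with O–C16 (opens the lactone). This leaves a C2–C11 enal and a C12–C1/C15–C17 bromomethyl enoate.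
Forward: geraniol is extended at C9 to enal 11 and but-2-ynal is elaborated to bromide 19. Their union builds the five-membered lactone first, alkyne metathesis then closes the 14-ring, and the alkyne is turned into the methyl-bearing epoxide.
Stereochemistry: C13 comes from a catalytic asymmetric allylation of but-2-ynal. C1/C2 come from a ligand-controlled chromium allylation (cis through a chair transition state). The C11=C12 geometry comes from trans-hydrostannation, and C11/C12 from oxygen delivery by the C13 hydroxyl. The two E-alkenes come from geraniol and an E-selective SeO2 oxidation.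

Key step: step 14

Assumption: for the carbazole bis(oxazoline)–chromium catalyst of step 13, the (R,R)-ligand is taken to send the allylchromium to the Re face of enal 11; if the sense proves opposite, the (S,S)-ligand is used and nothing else changes.

Step 1
Reactants: 1 geraniol
Product: 2 geranyl tert-butyldimethylsilyl ether
Conditions: TBSCl, imidazole, DMF, 0 °C → rt
Reagents that add atoms: tert-butyldimethylsilyl chloride, CC(C)(C)[Si](C)(C)Cl
Why: Routine silylation of a primary allylic alcohol masks the C2 oxygen against the organolithium chemistry of step 4 and is removable with fluoride alone.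

Step 2
Reactants: 2 geranyl tert-butyldimethylsilyl ether
Product: 3 (2E,6E)-8-[(tert-butyldimethylsilyl)oxy]-2,6-dimethylocta-2,6-dien-1-ol
Conditions: SeO2 (cat.), t-BuOOH, salicylic acid (cat.), CH2Cl2, 0 °C → rt
Reagents that add atoms: tert-butyl hydroperoxide, CC(C)(C)OO
Why: Selenium dioxide allylic oxidation (ene reaction, then [2,3]-sigmatropic shift) attacks the more electron-rich distal alkene at its E-methyl group, which oxygenates the future C9 and fixes the C7=C8 E-geometry.

Step 3
Reactants: 3 (2E,6E)-8-[(tert-butyldimethylsilyl)oxy]-2,6-dimethylocta-2,6-dien-1-ol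
Product: 4 (2E,6E)-8-bromo-3,7-dimethylocta-2,6-dien-1-yl tert-butyldimethylsilyl ether
Conditions: CBr4, PPh3, CH2Cl2, 0 °C
Reagents that add atoms: carbon tetrabromide, BrC(Br)(Br)Br
Why: The Appel reaction replaces the primary allylic hydroxyl by SN2 attack on the oxyphosphonium salt under neutral conditions, without allylic transposition or loss of the silyl ether.

Step 4
Reactants: 5 1-(trimethylsilyl)propyne; 4 (2E,6E)-8-bromo-3,7-dimethylocta-2,6-dien-1-yl tert-butyldimethylsilyl ether
Product: 7 (2E,6E)-1-[(tert-butyldimethylsilyl)oxy]-3,7-dimethyl-11-(trimethylsilyl)undeca-2,6-dien-10-yne, via lithiated silylpropyne 6 (not isolated)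
Conditions: 5, n-BuLi, THF, −20 °C; then 4, −78 °C → rt
Reagents that add atoms: none
Why: Propargylic lithiation and SN2 alkylation with a primary allylic bromide forms C9–C10, and the silyl cap keeps the anion reacting at its propargylic rather than its allenic terminus.

Step 5
Reactants: 7 (2E,6E)-1-[(tert-butyldimethylsilyl)oxy]-3,7-dimethyl-11-(trimethylsilyl)undeca-2,6-dien-10-yne
Product: 8 (2E,6E)-3,7-dimethylundeca-2,6-dien-10-yn-1-ol
Conditions: TBAF (2.5 equiv), THF, 0 °C → rt
Reagents that add atoms: none
Why: Fluoride-mediated desilylation cleaves the C(sp)–Si and the O–Si bond in one operation, driven by Si–F bond formation, and touches nothing else in the dienyne.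

Step 6
Reactants: 8 (2E,6E)-3,7-dimethylundeca-2,6-dien-10-yn-1-ol
Product: 10 (2E,6E)-3,7-dimethyldodeca-2,6-dien-10-yn-1-ol, via dilithio alkoxide-acetylide 9 (not isolated)
Conditions: n-BuLi (2.1 equiv), THF, −78 → −20 °C; MeI (1.1 equiv), −78 °C → rt
Reagents that add atoms: iodomethane, CI
Why: After double deprotonation, acetylide alkylation with one equivalent of iodomethane installs the methyl cap needed for metathesis, since the lithium alkoxide is far less nucleophilic in THF.

Step 7
Reactants: 10 (2E,6E)-3,7-dimethyldodeca-2,6-dien-10-yn-1-ol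
Product: 11 (2E,6E)-3,7-dimethyldodeca-2,6-dien-10-ynal
Conditions: MnO2, CH2Cl2, rt
Reagents that add atoms: none
Why: Manganese dioxide oxidation is selective for allylic alcohols, stops at the enal and preserves the C3=C4 E-geometry.

Step 8
Reactants: 12 but-2-ynal; 13 allyltributylstannane
Product: 14 (4S)-hept-1-en-5-yn-4-ol
Conditions: (S)-BINOL (20 mol %), Ti(OiPr)4 (10 mol %), 4 Å MS, CH2Cl2, −20 °C; aq. NaHCO3
Reagents that add atoms: none
Why: In the Keck asymmetric allylation the (S)-BINOL–titanium Lewis acid exposes the Si face of the ynal to the allylstannane, which sets C13 as S, the outcome for aldehydes whose substituent outranks the allyl CH2.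

Step 9
Reactants: 14 (4S)-hept-1-en-5-yn-4-ol
Product: 15 (4S)-4-[(tert-butyldimethylsilyl)oxy]hept-1-en-5-yne
Conditions: TBSCl, imidazole, DMF, rt
Reagents that add atoms: tert-butyldimethylsilyl chloride, CC(C)(C)[Si](C)(C)Cl
Why: Standard silylation gives a propargylic ether that is robust enough for steps 10–14 and is a poor leaving group toward the molybdenum catalyst.

Step 10
Reactants: 15 (4S)-4-[(tert-butyldimethylsilyl)oxy]hept-1-en-5-yne
Product: 16 (3S)-3-[(tert-butyldimethylsilyl)oxy]hex-4-ynal
Conditions: OsO4 (2 mol %), NaIO4, 2,6-lutidine, dioxane/H2O, rt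
Reagents that add atoms: sodium periodate, [Na+].[O-]I(=O)(=O)=O (terminal source of the aldehyde oxygen, relayed by OsO4)
Why: The Lemieux–Johnson cleavage takes the terminal alkene far faster than the internal alkyne and exposes C1 as an aldehyde, with lutidine buffering the β-silyloxy aldehyde against elimination.

Step 11
Reactants: 16 (3S)-3-[(tert-butyldimethylsilyl)oxy]hex-4-ynal; 17 methyl acrylate
Product: 18 methyl (5S)-5-[(tert-butyldimethylsilyl)oxy]-3-hydroxy-2-methylideneoct-6-ynoate (both C3 epimers)
Conditions: DABCO, methyl acrylate (excess), MeOH, rt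
Reagents that add atoms: none
Why: The Morita–Baylis–Hillman reaction joins C1 to C15 under a weak amine base that should not expel the poor silyloxide leaving group, and the new carbinol centre needs no control because step 12 erases it.

Step 12
Reactants: 18 methyl (5S)-5-[(tert-butyldimethylsilyl)oxy]-3-hydroxy-2-methylideneoct-6-ynoate
Product: 19 methyl (2Z,5S)-2-(bromomethyl)-5-[(tert-butyldimethylsilyl)oxy]oct-2-en-6-ynoate
Conditions: NBS, Me2S, CH2Cl2, 0 °C → rt
Reagents that add atoms: N-bromosuccinimide, O=C1CCC(=O)N1Br
Why: The alcohol is activated as an alkoxysulfonium salt (Corey–Kim-type reagent) and bromide attacks the methylidene carbon in SN2′ fashion, giving the conjugated Z-enoate with C14 cis to CH2Br under neutral conditions that spare silyl ether and alkyne.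

Step 13
Reactants: 11 (2E,6E)-3,7-dimethyldodeca-2,6-dien-10-ynal; 19 methyl (2Z,5S)-2-(bromomethyl)-5-[(tert-butyldimethylsilyl)oxy]oct-2-en-6-ynoate
Product: 21 (4S,5S)-4-{(2S)-2-[(tert-butyldimethylsilyl)oxy]pent-3-yn-1-yl}-5-[(1E,5E)-2,6-dimethylundeca-1,5-dien-9-yn-1-yl]-3-methylideneoxolan-2-one, via syn-hydroxy ester 20 (not isolated)
Conditions: CrCl2 (10 mol %), L* (12 mol %; L* = (R,R)-1,8-bis(4-isopropyl-2-oxazolinyl)-3,6-diphenylcarbazole), Mn, Cp2ZrCl2, LiCl, THF, rt; aq. work-up; then PPTS (cat.), CH2Cl2, rt
Reagents that add atoms: none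
Why: In this catalytic asymmetric Nozaki–Hiyama–Kishi 2-(alkoxycarbonyl)allylation followed by lactonisation, the allylchromium attacks through C1; the C15 ester keeps C14 cis to the CH2–Cr terminus, so the chair transition state gives the syn adduct and hence the cis-lactone, while the tridentate ligand, not remote C13, selects the Re face of the enal and sets C1 and C2 as S,S.

Step 14
Reactants: 21 cis-lactone diyne
Product: 22 (1S,2S,13S)-13-[(tert-butyldimethylsilyl)oxy]-20-norcembra-3E,7E,15(17)-trien-11-yn-16,2-olide
Conditions: [(4-MeOC6H4)C≡Mo(OSiPh3)3] (10–15 mol %), 5 Å MS, toluene (2 mM), rt → 60 °C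
Reagents that add atoms: none
Why: The molybdenum alkylidyne adds to one methyl-capped alkyne of 21 by [2+2] cycloaddition, the metallacyclobutadiene cycloreverts to a substrate-bound alkylidyne, and the same sequence on the second alkyne forms C11≡C12 and releases but-2-yne. The reaction type is ring-closing alkyne metathesis as established for macrocycles that carry esters and propargylic silyl ethers. The 14-membered ring closes end-to-end between the two alkyne termini under high dilution, and sequestration of but-2-yne in the 5 Å sieves drives the equilibrium toward the cycloalkyne. No stereocentre is formed, C1, C2 and C13 are spectators, and a ring of this size can hold the linear C10–C11≡C12–C13 unit. The step needs selectivity for alkynes over the two trisubstituted alkenes, the exo-methylene enoate and the lactone carbonyl, which the silanolate-tempered alkylidyne provides because it does not engage C=C or C=O bonds. The bulky, poorly leaving OTBS group at C13 protects the propargylic position from ionisation at the Lewis-acidic metal.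

Step 15
Reactants: 22 cycloalkyne silyl ether
Product: 23 (1S,2S,13S)-13-hydroxy-20-norcembra-3E,7E,15(17)-trien-11-yn-16,2-olide
Conditions: HF·pyridine, pyridine, THF, 0 °C → rt
Reagents that add atoms: none
Why: Buffered HF desilylation frees the C13 hydroxyl without the basic fluoride conditions that could add to or isomerise the α-methylene lactone.

Step 16
Reactants: 23 macrocyclic propargylic alcohol
Product: 24 (1S,2S,13S,11Z)-13-hydroxy-12-(tributylstannyl)-20-norcembra-3E,7E,11,15(17)-tetraen-16,2-olide
Conditions: [Cp*RuCl]4 (2.5 mol %), Bu3SnH (slow addition), CH2Cl2, rt, dark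
Reagents that add atoms: tributyltin hydride, CCCC[SnH](CCCC)CCCC
Why: In the ruthenium-catalysed hydroxyl-directed trans-hydrostannation a hydrogen bond from the C13–OH to the Ru–Cl unit orients the alkyne so that tin goes to proximal C12 and hydrogen to C11 on the opposite side, while slow addition with exclusion of light and air suppresses radical addition to the exo-methylene group.

Step 17
Reactants: 24 alkenylstannane
Product: 25 (1S,2S,13S)-13-hydroxycembra-3E,7E,11E,15(17)-tetraen-16,2-olide
Conditions: MeI, CuTC, [Ph2PO2][NBu4], Pd(PPh3)4 (10 mol %), DMF, rt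
Reagents that add atoms: iodomethane, CI
Why: The copper-assisted Stille-type methyl coupling transmetalates tin to copper with the phosphinate as tin scavenger and couples with retention of geometry, placing C20 on C12 of an E-alkene while tolerating the free alcohol.

Step 18
Reactants: 25 (E)-2-methyl allylic alcohol
Product: 26 (1S,2S,11S,12S,13S)-11,12-epoxy-13-hydroxycembra-3E,7E,15(17)-trien-16,2-olide
Conditions: VO(acac)2 (5 mol %), t-BuOOH (decane), CH2Cl2, 0 °C → rt
Reagents that add atoms: tert-butyl hydroperoxide, CC(C)(C)OO
Why: In the vanadium-catalysed hydroxyl-directed epoxidation the C13 vanadate delivers oxygen to the alkene face it overhangs in the rotamer that places C13–H next to the C20 methyl (minimised A1,2 strain), which should give the erythro epoxy alcohol matching the target at C11 and C12 and leave the undirected C3=C4 and C7=C8 alkenes and the electron-poor enoate untouched.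

Step 19
Reactants: 26 epoxy alcohol
Product: 27 (1S,2S,11S,12R,13S)-13-acetoxy-11,12-epoxycembra-3E,7E,15(17)-trien-16,2-olide (CNP0146076.2)
Conditions: Ac2O, DMAP (cat.), pyridine, 0 °C → rt
Reagents that add atoms: acetic anhydride, CC(=O)OC(C)=O
Why: DMAP-catalysed acetylation of the secondary alcohol leaves the epoxide and lactone alone, and the C12 descriptor changes from S to R only because acetoxy-bearing C13 now outranks C11.

**Compound list**

1 | geraniol | CC(C)=CCC/C(C)=C/CO | starting material
2 | geranyl tert-butyldimethylsilyl ether | CC(C)=CCC/C(C)=C/CO[Si](C)(C)C(C)(C)C | intermediate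
3 | (2E,6E)-8-[(tert-butyldimethylsilyl)oxy]-2,6-dimethylocta-2,6-dien-1-ol | OC/C(C)=C/CC/C(C)=C/CO[Si](C)(C)C(C)(C)C | intermediate
4 | (2E,6E)-8-bromo-3,7-dimethylocta-2,6-dien-1-yl tert-butyldimethylsilyl ether | BrC/C(C)=C/CC/C(C)=C/CO[Si](C)(C)C(C)(C)C | intermediate
5 | 1-(trimethylsilyl)propyne | CC#C[Si](C)(C)C | starting material
6 | 3-lithio-1-(trimethylsilyl)propyne | [Li]CC#C[Si](C)(C)C | intermediate
7 | (2E,6E)-1-[(tert-butyldimethylsilyl)oxy]-3,7-dimethyl-11-(trimethylsilyl)undeca-2,6-dien-10-yne | C[Si](C)(C)C#CCC/C(C)=C/CC/C(C)=C/CO[Si](C)(C)C(C)(C)C | intermediate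
8 | (2E,6E)-3,7-dimethylundeca-2,6-dien-10-yn-1-ol | C#CCC/C(C)=C/CC/C(C)=C/CO | intermediate
9 | dilithio alkoxide-acetylide of 8 | [Li]C#CCC/C(C)=C/CC/C(C)=C/CO[Li] | intermediate
10 | (2E,6E)-3,7-dimethyldodeca-2,6-dien-10-yn-1-ol | CC#CCC/C(C)=C/CC/C(C)=C/CO | intermediate
11 | (2E,6E)-3,7-dimethyldodeca-2,6-dien-10-ynal (C2–C11 enal) | CC#CCC/C(C)=C/CC/C(C)=C/C=O | intermediate
12 | but-2-ynal | CC#CC=O | starting material
13 | allyltributylstannane | C=CC[Sn](CCCC)(CCCC)CCCC | starting material
14 | (4S)-hept-1-en-5-yn-4-ol | C=CC[C@H](O)C#CC | intermediate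
15 | (4S)-4-[(tert-butyldimethylsilyl)oxy]hept-1-en-5-yne | C=CC[C@H](O[Si](C)(C)C(C)(C)C)C#CC | intermediate
16 | (3S)-3-[(tert-butyldimethylsilyl)oxy]hex-4-ynal | O=CC[C@H](O[Si](C)(C)C(C)(C)C)C#CC | intermediate
17 | methyl acrylate | C=CC(=O)OC | starting material
18 | methyl (5S)-5-[(tert-butyldimethylsilyl)oxy]-3-hydroxy-2-methylideneoct-6-ynoate, C3 epimers | C=C(C(=O)OC)C(O)C[C@H](O[Si](C)(C)C(C)(C)C)C#CC | intermediate
19 | methyl (2Z,5S)-2-(bromomethyl)-5-[(tert-butyldimethylsilyl)oxy]oct-2-en-6-ynoate | COC(=O)/C(CBr)=C/C[C@H](O[Si](C)(C)C(C)(C)C)C#CC | intermediate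
20 | (1S,2S,13S)-syn-hydroxy ester: methyl acrylate bearing at C15 the C1 methine, free C2–OH, C13–OTBS, both alkynes methyl-capped | C=C(C(=O)OC)[C@H](C[C@H](O[Si](C)(C)C(C)(C)C)C#CC)[C@@H](O)/C=C(\C)CC/C=C(\C)CCC#CC | intermediate
21 | (4S,5S)-4-{(2S)-2-[(tert-butyldimethylsilyl)oxy]pent-3-yn-1-yl}-5-[(1E,5E)-2,6-dimethylundeca-1,5-dien-9-yn-1-yl]-3-methylideneoxolan-2-one (cis-lactone diyne) | C=C1C(=O)O[C@@H](/C=C(\C)CC/C=C(\C)CCC#CC)[C@H]1C[C@H](O[Si](C)(C)C(C)(C)C)C#CC | intermediate
22 | (1S,2S,13S)-13-[(tert-butyldimethylsilyl)oxy]-20-norcembra-3E,7E,15(17)-trien-11-yn-16,2-olide (14-membered cycloalkyne) | C=C1C(=O)O[C@H]2/C=C(\C)CC/C=C(\C)CCC#C[C@@H](O[Si](C)(C)C(C)(C)C)C[C@@H]12 | intermediate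
23 | (1S,2S,13S)-13-hydroxy-20-norcembra-3E,7E,15(17)-trien-11-yn-16,2-olide | C=C1C(=O)O[C@H]2/C=C(\C)CC/C=C(\C)CCC#C[C@@H](O)C[C@@H]12 | intermediate
24 | (1S,2S,13S,11Z)-13-hydroxy-12-(tributylstannyl)-20-norcembra-3E,7E,11,15(17)-tetraen-16,2-olide | C=C1C(=O)O[C@H]2/C=C(\C)CC/C=C(\C)CC/C=C(\[Sn](CCCC)(CCCC)CCCC)[C@@H](O)C[C@@H]12 | intermediate
25 | (1S,2S,13S)-13-hydroxycembra-3E,7E,11E,15(17)-tetraen-16,2-olide | C=C1C(=O)O[C@H]2/C=C(\C)CC/C=C(\C)CC/C=C(\C)[C@@H](O)C[C@@H]12 | intermediate
26 | (1S,2S,11S,12S,13S)-11,12-epoxy-13-hydroxycembra-3E,7E,15(17)-trien-16,2-olide | C=C1C(=O)O[C@H]2/C=C(\C)CC/C=C(\C)CC[C@@H]3O[C@@]3(C)[C@@H](O)C[C@@H]12 | intermediate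
27 | (1S,2S,11S,12R,13S)-13-acetoxy-11,12-epoxycembra-3E,7E,15(17)-trien-16,2-olide (CNP0146076.2) | C=C1C(=O)O[C@H]2/C=C(\C)CC/C=C(\C)CC[C@@H]3O[C@@]3(C)[C@@H](OC(C)=O)C[C@@H]12 | target

**Step count and risks**

Total step count: 19. Longest linear sequence: 14 steps from geraniol (steps 1–7, then 13–19). The second branch (steps 8–12) has 5 steps.

**Step 13.**
- What may go wrong: the ligand may give insufficient facial control on a β,β-disubstituted enal. The syn preference may also erode through E/Z equilibration of the allylchromium. Either way C1 and C2 would arise as mixtures.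
- Fallback: catalyst control is given up and C13 is used as an internal resolving centre. Setting out from 11 and 19, a stoichiometric zinc Barbier allylation (activated Zn, THF, 50 °C) lets the zinc alkoxide lactonise directly. The chair transition state of the Z-configured allylzinc still secures the cis ring fusion. The reaction should give 21 together with the (1R,2R,13S)-cis-lactone diyne F1. The two are diastereomers, so chromatography separates them and the route is rejoined at 21.

**Step 14.**
- What may go wrong: intermolecular metathesis may lead to oligomerisation if the cis-fused lactone holds the two alkyne arms apart. The catalyst may also decay gradually at the Lewis-basic enoate.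
- Fallback: the order of ring formation is reversed while the C11≡C12 closure is kept. Setting out from hydroxy ester 20, now isolated after the aqueous work-up of step 13, TESCl and imidazole give the C2 triethylsilyl ether diyne F2. Alkyne metathesis of this more flexible chain under the step 14 conditions gives the 14-membered cycloalkyne acrylate ester F3. PPTS in MeOH removes the triethylsilyl group selectively, and the freed C2 hydroxyl closes onto the methyl ester, returning to the route at 22.

**Step 18.**
- What may go wrong: facial selectivity may be poor if the macrocycle favours a rotamer about C12–C13 that presents the other alkene face to the vanadate. Slow undirected oxidation at C7=C8 may also compete.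
- Fallback: substrate-directed delivery is replaced by reagent control. Setting out from 25, a Sharpless asymmetric epoxidation is run (Ti(OiPr)4, L-(+)-diisopropyl tartrate, t-BuOOH, 4 Å MS, CH2Cl2, −20 °C). The (13S)-configured secondary allylic alcohol is the fast-reacting, erythro-selective partner of this tartrate. The route is rejoined at 26, and this fallback makes no compound outside the list (F0).

**Further compounds**

F1 | step 13 | (1R,2R,13S)-cis-lactone diyne, the C1/C2-inverted diastereomer of 21 | C=C1C(=O)O[C@H](/C=C(\C)CC/C=C(\C)CCC#CC)[C@@H]1C[C@H](O[Si](C)(C)C(C)(C)C)C#CC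
F2 | step 14 | C2 triethylsilyl ether of hydroxy ester 20 | C=C(C(=O)OC)[C@H](C[C@H](O[Si](C)(C)C(C)(C)C)C#CC)[C@@H](O[Si](CC)(CC)CC)/C=C(\C)CC/C=C(\C)CCC#CC
F3 | step 14 | 14-membered cycloalkyne with C1 2-(methoxycarbonyl)vinyl side chain, C2–OTES and C13–OTBS | C=C(C(=O)OC)[C@@H]1C[C@H](O[Si](C)(C)C(C)(C)C)C#CCC/C(C)=C/CC/C(C)=C/[C@@H]1O[Si](CC)(CC)CC
F0 | step 18 | none | none
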